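**Plan**

- Retrosynthesis: the five phenols are carried as benzyl ethers, and the C3–H and C4–H bonds are traced back to a C3=C4 double bond. That double bond is cut by ring-closing metathesis, the C3–O vanillate bond is traced to addition of the acid across a terminal alkyne, and the O1–C2 ether bond is cut to a ring A salicylaldehyde and a ring B propargylic acetate.
- Forward: the ring A aldehyde and the ring B propargylic acetate are joined through O1–C2, the aldehyde becomes the vinyl group, the vanillic acid unit is added to the alkyne, and ring C is closed last between C3 and C4.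
- Enabling feature: the C3–C4 bond of ring C joins the ester-bearing C3 to the carbon on ring A carbon C4a, so it can be made as the C3=C4 bond of an enol ester. O1 and the ring A carbons C8a and C4a hold the ring A vinyl group and the 1-acyloxyvinyl group in reach for a six-membered closure.
- Stereochemistry: C2 is set by catalyst control in a copper/pybox propargylic etherification. C3 is set by substrate control, hydrogenating the enol ester on the face away from the C2 aryl group (2,3-cis, 2R,3R).

Key step: step 6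

Assumption: (R,R)-Ph-pybox is taken to deliver the (S)-propargylic ether in step 3; if the sense of induction proves opposite, the (S,S)-ligand is used with no other change.

**Step 1**
Reactants: 1 3,5-bis(benzyloxy)phenol
Product: 2 2,4-bis(benzyloxy)-6-hydroxybenzaldehyde
Conditions: MgCl2, Et3N, (CH2O)n, MeCN, reflux
Reagents that add atoms: paraformaldehyde (as formaldehyde), C=O
Why: Magnesium-mediated ortho-formylation of a phenol (Casnati–Skattebøl reaction): the magnesium phenoxide delivers formaldehyde only next to the OH, the two ortho positions are equivalent, and a second formaldehyde accepts the hydride, so the chelated salicylaldehyde should be the only isomer.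

**Step 2**
Reactants: 3 3,4-bis(benzyloxy)benzaldehyde
Product: 5 rac-1-[3,4-bis(benzyloxy)phenyl]prop-2-yn-1-yl acetate, via bromomagnesium propargylic alkoxide 4 (not isolated)
Conditions: HC≡CMgBr, THF, 0 °C; then Ac2O, DMAP (cat.), 0 °C → rt
Reagents that add atoms: ethynylmagnesium bromide, C#C[Mg]Br; acetic anhydride, CC(=O)OC(C)=O
Why: Grignard 1,2-addition to the aldehyde followed by O-acetylation of the magnesium alkoxide in the same flask; the racemate is wanted because the next step is enantioconvergent.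

**Step 3**
Reactants: 2 2,4-bis(benzyloxy)-6-hydroxybenzaldehyde; 5 rac-1-[3,4-bis(benzyloxy)phenyl]prop-2-yn-1-yl acetate
Product: 6 (S)-2,4-bis(benzyloxy)-6-{[1-(3,4-bis(benzyloxy)phenyl)prop-2-yn-1-yl]oxy}benzaldehyde
Conditions: (CuOTf)2·C6H6 (2.5 mol %), (R,R)-Ph-pybox (10 mol %), i-Pr2NEt, CH2Cl2, −20 °C
Reagents that add atoms: none
Why: Copper-catalysed asymmetric propargylic substitution (etherification with a phenol): the monovalent copper acetylide of either enantiomer of 5 loses acetate to a common copper allenylidene, the pybox ligand directs the phenoxide to one face of the γ-carbon and so sets the future C2, and the formyl group makes the phenol more acidic and the ring less nucleophilic so that O-attack should outrun C-propargylation.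

**Step 4**
Reactants: 6 (S)-2,4-bis(benzyloxy)-6-{[1-(3,4-bis(benzyloxy)phenyl)prop-2-yn-1-yl]oxy}benzaldehyde
Product: 7 (S)-1,5-bis(benzyloxy)-3-{[1-(3,4-bis(benzyloxy)phenyl)prop-2-yn-1-yl]oxy}-2-vinylbenzene
Conditions: Ph3PCH3Br, NaN(SiMe3)2, THF, 0 °C; then 6, −78 → 0 °C
Reagents that add atoms: methyltriphenylphosphonium bromide, C[P+](c1ccccc1)(c1ccccc1)c1ccccc1.[Br-]
Why: Wittig methylenation of the aryl aldehyde; the unstabilised ylide is too weak a base to remove the ether C–H or the alkyne C–H to any extent at low temperature, so the stereocentre and the terminal alkyne should be untouched.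

**Step 5**
Reactants: 7 (S)-1,5-bis(benzyloxy)-3-{[1-(3,4-bis(benzyloxy)phenyl)prop-2-yn-1-yl]oxy}-2-vinylbenzene; 8 4-(benzyloxy)-3-methoxybenzoic acid
Product: 9 (R)-3-[3,4-bis(benzyloxy)phenyl]-3-[3,5-bis(benzyloxy)-2-vinylphenoxy]prop-1-en-2-yl 4-(benzyloxy)-3-methoxybenzoate
Conditions: [RuCl2(p-cymene)]2 (2 mol %), P(2-furyl)3 (4 mol %), Na2CO3 (8 mol %), toluene, 50–60 °C
Reagents that add atoms: none
Why: Ruthenium-catalysed Markovnikov hydro-oxycarbonylation of a terminal alkyne: with a weakly donating phosphine on divalent ruthenium and a carbonate base, the carboxylate attacks the internal carbon of the π-bound alkyne to give the 1-acyloxyvinyl ester, and the stereocentre is not involved (its descriptor changes from S to R only through the priority rules).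

**Step 6**
Reactants: 9 (R)-3-[3,4-bis(benzyloxy)phenyl]-3-[3,5-bis(benzyloxy)-2-vinylphenoxy]prop-1-en-2-yl 4-(benzyloxy)-3-methoxybenzoate
Product: 10 (R)-5,7-bis(benzyloxy)-2-[3,4-bis(benzyloxy)phenyl]-2H-chromen-3-yl 4-(benzyloxy)-3-methoxybenzoate
Conditions: (H2IMes)(PCy3)Cl2Ru=CHPh (second-generation Grubbs catalyst, 5–10 mol %), 1,4-benzoquinone (20 mol %), toluene (0.005 M), 60 °C, Ar sparge, protected from light
Reagents that add atoms: none
Why: The ruthenium benzylidene exchanges onto the monosubstituted ring A vinyl group, the new carbene adds to the 1-acyloxyvinyl alkene in a [2+2] cycloaddition, and cycloreversion of the metallacyclobutane gives the C3=C4 bond and Ru=CH2, which leaves as ethene after the next turnover. The closest known reaction type is ring-closing metathesis of 2-vinylaryl allyl ethers to 2H-chromenes and of styrenes with enol ethers, silyl enol ethers or enol esters to cyclic enol derivatives. Ring C closes as a six-membered ring by this intramolecular cycloaddition–cycloreversion, the tether C4a–C8a–O1–C2 holding the two alkenes together. No stereocentre is formed and C2 is a spectator. The step needs the carbene to load on the styrene rather than on the enol ester, which the substitution pattern secures (monosubstituted against 1,1-disubstituted alkene), and this regiochemistry gives Ru=CH2 rather than an acyloxycarbene. It also needs the double bond to stay at C3=C4 and C2 to keep its configuration, which benzoquinone (quenching ruthenium hydrides), conjugation of C3=C4 with ring A, moderate temperature and exclusion of light (no electrocyclic opening of the chromene) should secure.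

**Step 7**
Reactants: 10 (R)-5,7-bis(benzyloxy)-2-[3,4-bis(benzyloxy)phenyl]-2H-chromen-3-yl 4-(benzyloxy)-3-methoxybenzoate
Product: 11 (2R,3R)-5,7-bis(benzyloxy)-2-[3,4-bis(benzyloxy)phenyl]chroman-3-yl 4-(benzyloxy)-3-methoxybenzoate
Conditions: H2 (1–4 atm), Rh/Al2O3 (5 wt %), EtOAc, rt, dark
Reagents that add atoms: none
Why: Heterogeneous syn-hydrogenation of the enol ester: allylic 1,2-strain with the C3 ester turns the C2 aryl group pseudo-axial, so the alkene should adsorb on the opposite face, placing H3 trans to the aryl group and the ester cis (C3 = R); rhodium is chosen over palladium because it should leave the benzyl ethers, the allylic and benzylic C2–O1 bond and the vinylic C–O bond intact.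

**Step 8**
Reactants: 11 (2R,3R)-5,7-bis(benzyloxy)-2-[3,4-bis(benzyloxy)phenyl]chroman-3-yl 4-(benzyloxy)-3-methoxybenzoate
Product: 12 (2R,3R)-2-(3,4-dihydroxyphenyl)-5,7-dihydroxychroman-3-yl 4-hydroxy-3-methoxybenzoate (3-O-vanilloyl-(−)-epicatechin, CNP0302437.1)
Conditions: H2 (1 atm), Pd(OH)2/C, THF–MeOH, rt
Reagents that add atoms: none
Why: Hydrogenolysis of the five O-benzyl ethers over palladium, conditions under which the alkyl benzoate-type ester, the ring C ether and both stereocentres of benzylated flavan-3-ol esters are known to survive.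

**Compound list**

1 | 3,5-bis(benzyloxy)phenol | Oc1cc(OCc2ccccc2)cc(OCc2ccccc2)c1 | starting material
2 | 2,4-bis(benzyloxy)-6-hydroxybenzaldehyde | O=Cc1c(O)cc(OCc2ccccc2)cc1OCc1ccccc1 | intermediate
3 | 3,4-bis(benzyloxy)benzaldehyde | O=Cc1ccc(OCc2ccccc2)c(OCc2ccccc2)c1 | starting material
4 | bromomagnesium 1-[3,4-bis(benzyloxy)phenyl]prop-2-yn-1-olate (racemic) | C#CC(O[Mg]Br)c1ccc(OCc2ccccc2)c(OCc2ccccc2)c1 | intermediate
5 | rac-1-[3,4-bis(benzyloxy)phenyl]prop-2-yn-1-yl acetate | C#CC(OC(C)=O)c1ccc(OCc2ccccc2)c(OCc2ccccc2)c1 | intermediate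
6 | (S)-2,4-bis(benzyloxy)-6-{[1-(3,4-bis(benzyloxy)phenyl)prop-2-yn-1-yl]oxy}benzaldehyde | O=Cc1c(OCc2ccccc2)cc(OCc2ccccc2)cc1O[C@H](c1ccc(OCc2ccccc2)c(OCc2ccccc2)c1)C#C | intermediate
7 | (S)-1,5-bis(benzyloxy)-3-{[1-(3,4-bis(benzyloxy)phenyl)prop-2-yn-1-yl]oxy}-2-vinylbenzene | C=Cc1c(OCc2ccccc2)cc(OCc2ccccc2)cc1O[C@H](c1ccc(OCc2ccccc2)c(OCc2ccccc2)c1)C#C | intermediate
8 | 4-(benzyloxy)-3-methoxybenzoic acid | COc1cc(C(=O)O)ccc1OCc1ccccc1 | starting material
9 | (R)-3-[3,4-bis(benzyloxy)phenyl]-3-[3,5-bis(benzyloxy)-2-vinylphenoxy]prop-1-en-2-yl 4-(benzyloxy)-3-methoxybenzoate | C=Cc1c(OCc2ccccc2)cc(OCc2ccccc2)cc1O[C@H](c1ccc(OCc2ccccc2)c(OCc2ccccc2)c1)C(=C)OC(=O)c1ccc(OCc2ccccc2)c(OC)c1 | intermediate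
10 | (R)-5,7-bis(benzyloxy)-2-[3,4-bis(benzyloxy)phenyl]-2H-chromen-3-yl 4-(benzyloxy)-3-methoxybenzoate | COc1cc(C(=O)OC2=Cc3c(OCc4ccccc4)cc(OCc4ccccc4)cc3O[C@@H]2c2ccc(OCc3ccccc3)c(OCc3ccccc3)c2)ccc1OCc1ccccc1 | intermediate
11 | (2R,3R)-5,7-bis(benzyloxy)-2-[3,4-bis(benzyloxy)phenyl]chroman-3-yl 4-(benzyloxy)-3-methoxybenzoate | COc1cc(C(=O)O[C@@H]2Cc3c(OCc4ccccc4)cc(OCc4ccccc4)cc3O[C@@H]2c2ccc(OCc3ccccc3)c(OCc3ccccc3)c2)ccc1OCc1ccccc1 | intermediate
12 | (2R,3R)-2-(3,4-dihydroxyphenyl)-5,7-dihydroxychroman-3-yl 4-hydroxy-3-methoxybenzoate | COc1cc(C(=O)O[C@@H]2Cc3c(O)cc(O)cc3O[C@@H]2c2ccc(O)c(O)c2)ccc1O | target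

**Count**

Total steps: 8. Longest linear sequence: 7 steps (steps 1, 3, 4, 5, 6, 7, 8 from compound 1; equally steps 2–8 from compound 3).

**Steps most likely to fail**

Step 6 (ring-closing metathesis). The benzylidene formed on the ring A vinyl group may rest as an oxygen-chelated species and fail to engage the hindered 1,1-disubstituted enol ester, or ruthenium hydrides may move the double bond towards C2 and erase the stereocentre. The fallback moves the ring closure to a lower oxidation level and sets out from 7.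
- The alkyne is semi-hydrogenated (H2, Pd/CaCO3 poisoned with Pb(OAc)2, quinoline, EtOAc) to (S)-1,5-bis(benzyloxy)-3-{[1-(3,4-bis(benzyloxy)phenyl)prop-2-en-1-yl]oxy}-2-vinylbenzene F1.
- F1 is closed with the same ruthenium catalyst in CH2Cl2 at 40 °C, a standard 2H-chromene metathesis between two monosubstituted alkenes, to (S)-5,7-bis(benzyloxy)-2-[3,4-bis(benzyloxy)phenyl]-2H-chromene F2.
- Hydroboration–oxidation (BH3·SMe2, THF; then NaOH, H2O2) on the face away from the C2 aryl group should give (2R,3S)-5,7-bis(benzyloxy)-2-[3,4-bis(benzyloxy)phenyl]chroman-3-ol F3.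
- Dess–Martin oxidation gives (R)-5,7-bis(benzyloxy)-2-[3,4-bis(benzyloxy)phenyl]chroman-3-one F4.
- Reduction with LiBH(s-Bu)3 at −78 °C, hydride arriving anti to the aryl group, gives (2R,3R)-5,7-bis(benzyloxy)-2-[3,4-bis(benzyloxy)phenyl]chroman-3-ol F5.
- Esterification of F5 with acid 8 (EDC, DMAP, CH2Cl2) returns to the route at 11, leaving only step 8.

Step 3 (copper-catalysed etherification). The allenylidene may be captured at a ring carbon of the electron-rich phenol (Friedel–Crafts propargylation) instead of at oxygen, or the face selection may be insufficient. The fallback sets the stereocentre first and forms the ether bond by stereospecific substitution; it sets out from 3.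
- Zinc-mediated asymmetric alkynylation (Me2Zn, trimethylsilylacetylene, the ProPhenol antipode that gives the S carbinol, toluene) gives (S)-1-[3,4-bis(benzyloxy)phenyl]-3-(trimethylsilyl)prop-2-yn-1-ol F6.
- Mitsunobu reaction of F6 with phenol 2 (PPh3, DIAD, toluene, −20 °C, the low temperature and non-polar solvent chosen to hold back ionisation of the electron-rich benzylic alcohol) should give, with inversion, (R)-2,4-bis(benzyloxy)-6-{[1-(3,4-bis(benzyloxy)phenyl)-3-(trimethylsilyl)prop-2-yn-1-yl]oxy}benzaldehyde F7.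
- Desilylation (K2CO3, MeOH) returns to the route at 6.

Step 5 (addition of the acid to the alkyne). A ruthenium vinylidene pathway may give the anti-Markovnikov enol ester at this hindered alkyne, or the metal may ionise the propargylic aryl ether. The fallback fixes the regiochemistry with boron and then forms the C–O bond by oxidative coupling; it sets out from 7.
- Copper-catalysed α-selective protoboration ((SIMes)CuCl, NaOt-Bu, B2pin2, MeOH, THF), in which the propargylic oxygen directs boron to the internal carbon, gives 2-{(S)-3-[3,4-bis(benzyloxy)phenyl]-3-[3,5-bis(benzyloxy)-2-vinylphenoxy]prop-1-en-2-yl}-4,4,5,5-tetramethyl-1,3,2-dioxaborolane F8.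
- KHF2 in aqueous MeOH converts it into potassium (S)-{3-[3,4-bis(benzyloxy)phenyl]-3-[3,5-bis(benzyloxy)-2-vinylphenoxy]prop-1-en-2-yl}trifluoroborate F9.
- Chan–Lam-type coupling of F9 with acid 8 (Cu(OAc)2, DMAP, 4 Å molecular sieves, O2, CH2Cl2, 40 °C) returns to the route at 9.

**Further compounds**

F1 | step 6 | (S)-1,5-bis(benzyloxy)-3-{[1-(3,4-bis(benzyloxy)phenyl)prop-2-en-1-yl]oxy}-2-vinylbenzene | C=Cc1c(OCc2ccccc2)cc(OCc2ccccc2)cc1O[C@H](c1ccc(OCc2ccccc2)c(OCc2ccccc2)c1)C=C
F2 | step 6 | (S)-5,7-bis(benzyloxy)-2-[3,4-bis(benzyloxy)phenyl]-2H-chromene | C1=Cc2c(OCc3ccccc3)cc(OCc3ccccc3)cc2O[C@@H]1c1ccc(OCc2ccccc2)c(OCc2ccccc2)c1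
F3 | step 6 | (2R,3S)-5,7-bis(benzyloxy)-2-[3,4-bis(benzyloxy)phenyl]chroman-3-ol | O[C@H]1Cc2c(OCc3ccccc3)cc(OCc3ccccc3)cc2O[C@@H]1c1ccc(OCc2ccccc2)c(OCc2ccccc2)c1
F4 | step 6 | (R)-5,7-bis(benzyloxy)-2-[3,4-bis(benzyloxy)phenyl]chroman-3-one | O=C1Cc2c(OCc3ccccc3)cc(OCc3ccccc3)cc2O[C@@H]1c1ccc(OCc2ccccc2)c(OCc2ccccc2)c1
F5 | step 6 | (2R,3R)-5,7-bis(benzyloxy)-2-[3,4-bis(benzyloxy)phenyl]chroman-3-ol | O[C@@H]1Cc2c(OCc3ccccc3)cc(OCc3ccccc3)cc2O[C@@H]1c1ccc(OCc2ccccc2)c(OCc2ccccc2)c1
F6 | step 3 | (S)-1-[3,4-bis(benzyloxy)phenyl]-3-(trimethylsilyl)prop-2-yn-1-ol | O[C@@H](c1ccc(OCc2ccccc2)c(OCc2ccccc2)c1)C#C[Si](C)(C)C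
F7 | step 3 | (R)-2,4-bis(benzyloxy)-6-{[1-(3,4-bis(benzyloxy)phenyl)-3-(trimethylsilyl)prop-2-yn-1-yl]oxy}benzaldehyde | O=Cc1c(OCc2ccccc2)cc(OCc2ccccc2)cc1O[C@H](c1ccc(OCc2ccccc2)c(OCc2ccccc2)c1)C#C[Si](C)(C)C
F8 | step 5 | 2-{(S)-3-[3,4-bis(benzyloxy)phenyl]-3-[3,5-bis(benzyloxy)-2-vinylphenoxy]prop-1-en-2-yl}-4,4,5,5-tetramethyl-1,3,2-dioxaborolane | C=Cc1c(OCc2ccccc2)cc(OCc2ccccc2)cc1O[C@H](c1ccc(OCc2ccccc2)c(OCc2ccccc2)c1)C(=C)B1OC(C)(C)C(C)(C)O1
F9 | step 5 | potassium (S)-{3-[3,4-bis(benzyloxy)phenyl]-3-[3,5-bis(benzyloxy)-2-vinylphenoxy]prop-1-en-2-yl}trifluoroborate | C=Cc1c(OCc2ccccc2)cc(OCc2ccccc2)cc1O[C@H](c1ccc(OCc2ccccc2)c(OCc2ccccc2)c1)C(=C)[B-](F)(F)F.[K+]
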